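A direct plan would acylate phloroglucinol A1 with the (S)-2-methylbutanoyl group to the ketone A2, C-prenylate A2 to A3, and join A3 to the pyrone A4 through a one-carbon electrophile.
Its weakest steps would be the two electrophilic substitutions on a ring that offers equivalent positions and free hydroxyl groups.
The Friedel–Crafts acylation would expose the α-branched acyl donor to a strong Lewis acid (enolisation or ketene formation, loss of ee) and would not stop cleanly at one acyl group.
The C-prenylation would compete with O-alkylation and with a second prenylation, so that A3 could be had only at partial conversion.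
Both losses would fall on the fragment that carries the stereocentre.

The arene is not substituted but made. The six ring carbons and the acyl carbonyl of the acylphloroglucinol (ring A) are a folded 3,5,7-triketo ester, and such a chain is stored as a 4-hydroxy-6-(2-oxoalkyl)-2-pyrone. The route therefore assembles the unsymmetrical methylene-bridged bis(4-hydroxy-2-pyrone) 18: ring B, and a second pyrone that carries prenyl at C5 and the (S)-3-methyl-2-oxopentyl chain at C6. Mg(OMe)2 opens the lactones, and one Claisen closure between the side-chain CH2 and the former lactone carbonyl gives the hexasubstituted ring with acyl, prenyl and bridge in place. No aromatic acylation or prenylation remains; ring B is re-closed last.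

Key step: step 9

Remark: simple 4-hydroxy-2-pyrones are opened by Mg(OMe)2 in methanol, so ring B is assumed to open in step 9 and is closed again in step 10; material that keeps ring B intact passes step 10 unchanged.

Step 1
Reactants: 1 methyl 3-oxopentanoate; 2 N-methoxy-N-methylpropanamide
Product: 3 methyl 4-methyl-3,5-dioxoheptanoate
Conditions: 1 (1.3 eq), LiN(i-Pr)2 (2.6 eq), THF, −78 → 0 °C; 2 (1.0 eq), −78 → 0 °C, 2 h; 1 M HCl
Reagents that add atoms: N-methoxy-N-methylpropanamide (2), CCC(=O)N(C)OC
Why: Claisen-type C-acylation of the β-keto ester dianion at its γ-carbon, stopped at the ketone by the chelated adduct of the N-methoxy-N-methylamide (Weinreb ketone synthesis); the C4 centre is of no consequence because it becomes sp2 in step 2.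

Step 2
Reactants: 3 methyl 4-methyl-3,5-dioxoheptanoate
Product: 4 6-ethyl-4-hydroxy-5-methyl-2H-pyran-2-one
Conditions: DBU (1.5 eq), toluene, 110 °C, 3 h; 1 M HCl
Reagents that add atoms: none
Why: base-mediated lactonisation of a 3,5-dioxo ester, in which the enol oxygen at C5 attacks the ester in a six-membered closure and loss of methanol leads to the pyronate as the thermodynamic sink.

Step 3
Reactants: 5 methyl 3-oxobutanoate (methyl acetoacetate); 6 1-bromo-3-methylbut-2-ene (prenyl bromide)
Product: 7 methyl 7-methyl-3-oxooct-6-enoate
Conditions: LiN(i-Pr)2 (2.1 eq), THF, 0 °C, 30 min; 6 (1.0 eq), 0 °C → rt; 1 M HCl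
Reagents that add atoms: prenyl bromide (6), CC(C)=CCBr
Why: γ-alkylation of the β-keto ester dianion, whose terminal carbanion displaces the primary allylic bromide by SN2 without allylic transposition.

Step 4
Reactants: 7 methyl 7-methyl-3-oxooct-6-enoate; 8 N-methoxy-N-methylacetamide
Product: 9 methyl 4-acetyl-7-methyl-3-oxooct-6-enoate
Conditions: 7 (1.3 eq), LiN(i-Pr)2 (2.6 eq), THF, −78 → 0 °C; 8 (1.0 eq), −78 → 0 °C, 2 h; 1 M HCl
Reagents that add atoms: N-methoxy-N-methylacetamide (8), CC(=O)N(C)OC
Why: second dianion formation at the only γ-position (C4, which already bears the prenyl group) and C-acylation as in step 1 (Weinreb ketone synthesis); the C4 centre is lost on lactonisation.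

Step 5
Reactants: 9 methyl 4-acetyl-7-methyl-3-oxooct-6-enoate
Product: 10 4-hydroxy-6-methyl-5-(3-methylbut-2-en-1-yl)-2H-pyran-2-one
Conditions: DBU (1.5 eq), toluene, 110 °C, 3 h; cold 1 M HCl
Reagents that add atoms: none
Why: lactonisation as in step 2, where only the acetyl oxygen can close a six-membered lactone, so prenyl is fixed at C5 and methyl at C6; the medium is basic, so the prenyl group and the neighbouring hydroxyl do not cyclise.

Step 6
Reactants: 11 (S)-2-methylbutanoic acid; 12 N,O-dimethylhydroxylamine hydrochloride
Product: 14 (S)-N-methoxy-N,2-dimethylbutanamide, via acyl imidazole 13 (not isolated)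
Conditions: 1,1'-carbonyldiimidazole (1.1 eq), CH2Cl2, 0 °C → rt, 1 h; 12 (1.2 eq), rt, 12 h; 1 M HCl wash
Reagents that add atoms: N,O-dimethylhydroxylamine hydrochloride (12), CNOC.Cl
Why: amide formation through the acyl imidazole with no base stronger than imidazole present, so the α-stereocentre of 11 is carried over unchanged.

Step 7
Reactants: 10 4-hydroxy-6-methyl-5-(3-methylbut-2-en-1-yl)-2H-pyran-2-one; 14 (S)-N-methoxy-N,2-dimethylbutanamide
Product: 15 4-hydroxy-6-[(3S)-3-methyl-2-oxopentyl]-5-(3-methylbut-2-en-1-yl)-2H-pyran-2-one
Conditions: LiN(i-Pr)2 (2.3 eq), THF–DMPU, −78 → −30 °C, 1 h; 14 (1.1 eq), −78 → 0 °C, 2 h; 1 M HCl, 0 °C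
Reagents that add atoms: (S)-N-methoxy-N,2-dimethylbutanamide (14), CC[C@H](C)C(=O)N(C)OC
Why: the pyrone dianion (pyronate plus vinylogous deprotonation of the 6-methyl group, the only such site) is C-acylated by the N-methoxy-N-methylamide (Weinreb ketone synthesis), whose chelated adduct prevents a second addition; the stereocentre comes from 14 and should not be deprotonated at low temperature (ee to be checked by chiral HPLC).

Step 8
Reactants: 15 4-hydroxy-6-[(3S)-3-methyl-2-oxopentyl]-5-(3-methylbut-2-en-1-yl)-2H-pyran-2-one; 4 6-ethyl-4-hydroxy-5-methyl-2H-pyran-2-one; 16 formaldehyde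
Product: 18 6-ethyl-4-hydroxy-3-({4-hydroxy-6-[(3S)-3-methyl-2-oxopentyl]-5-(3-methylbut-2-en-1-yl)-2-oxo-2H-pyran-3-yl}methyl)-5-methyl-2H-pyran-2-one, via 3-methylidene dione 17 (not isolated)
Conditions: 4 (3 eq), 37% aqueous CH2O (1.5 eq, added over 2 h), DABCO (0.1 eq), EtOH, 40 °C, 6 h; chromatography, excess 4 recovered
Reagents that add atoms: formaldehyde (16), C=O
Why: Knoevenagel condensation of formaldehyde with a 4-hydroxy-2-pyrone followed by Michael addition of the second pyrone to the 3-methylidene dione; C3 is the only nucleophilic ring carbon of either pyronate, and the excess of the cheap partner 4 should direct 15 into the mixed product.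

Step 9
Reactants: 18 6-ethyl-4-hydroxy-3-({4-hydroxy-6-[(3S)-3-methyl-2-oxopentyl]-5-(3-methylbut-2-en-1-yl)-2-oxo-2H-pyran-3-yl}methyl)-5-methyl-2H-pyran-2-one
Product: 20 methyl 4-methyl-3,5-dioxo-2-{[2,4,6-trihydroxy-3-[(2S)-2-methylbutanoyl]-5-(3-methylbut-2-en-1-yl)phenyl]methyl}heptanoate, via ring-opened diester 19 (not isolated)
Conditions: Mg(OMe)2 (10 eq), MeOH, 65 °C, Ar, 8 h; cold 1 M HCl to pH 4, EtOAc
Reagents that add atoms: methanol (solvent, delivered as Mg(OMe)2), CO
Why: Methoxide held on magnesium should open both lactones of 18 to the chelated diester 19, in which the CH2 between the two ketones of the prenylated arm attacks the ester carbonyl of its own half (Claisen condensation, six-membered, exo at the ester) and the resulting cyclohexanetrione enolises to the phenol. The closest known reaction is the Mg(OMe)2-induced rearrangement of 4-hydroxy-6-(2-oxoalkyl)-2-pyrones into acylphloroglucinols, the laboratory counterpart of the Claisen folding of a tetraketide. Ring A is thus closed by one C–C bond between the former side-chain methylene and the former lactone carbonyl, and the acyl group, the prenyl group and the bridge stand on alternate carbons because they were neighbouring chain substituents, not because of any positional choice. No stereocentre is formed: the sp3 centres of 19 disappear on aromatisation, and the (S) centre is left alone because its ketone is enolised only towards the doubly activated CH2. The step needs Claisen over aldol selectivity and the right carbanion–ester pair, and the substrate secures both: this CH2 is the only unsubstituted doubly activated carbon and its sole six-membered closure is this Claisen, while every closure through the other, substituted carbanions creates a quaternary carbon, cannot aromatise and stays reversible, so the triphenolate is the only sink. Ring B stays open as the chelated diketo ester of 20 and is re-closed in step 10.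

Step 10
Reactants: 20 methyl 4-methyl-3,5-dioxo-2-{[2,4,6-trihydroxy-3-[(2S)-2-methylbutanoyl]-5-(3-methylbut-2-en-1-yl)phenyl]methyl}heptanoate
Product: 21 6-ethyl-4-hydroxy-5-methyl-3-{[2,4,6-trihydroxy-3-[(2S)-2-methylbutanoyl]-5-(3-methylbut-2-en-1-yl)phenyl]methyl}-2H-pyran-2-one (target)
Conditions: DBU (4 eq), toluene, 90 °C, Ar, methanol distilled off, 3 h; cold 1 M HCl
Reagents that add atoms: none
Why: lactonisation of the 3,5-dioxo ester as in step 2; the pyronate is the thermodynamic sink, so an aryl lactone formed through a phenolic oxygen should be converted into it by acyl transfer, and the stereocentre, α to a ketone conjugated with the phenolates, is not at risk.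

Compound list

1 | methyl 3-oxopentanoate | CCC(=O)CC(=O)OC | starting material
2 | N-methoxy-N-methylpropanamide | CCC(=O)N(C)OC | starting material
3 | methyl 4-methyl-3,5-dioxoheptanoate (racemic at C4) | CCC(=O)C(C)C(=O)CC(=O)OC | intermediate
4 | 6-ethyl-4-hydroxy-5-methyl-2H-pyran-2-one | CCc1oc(=O)cc(O)c1C | intermediate
5 | methyl 3-oxobutanoate (methyl acetoacetate) | CC(=O)CC(=O)OC | starting material
6 | 1-bromo-3-methylbut-2-ene (prenyl bromide) | CC(C)=CCBr | starting material
7 | methyl 7-methyl-3-oxooct-6-enoate | CC(C)=CCCC(=O)CC(=O)OC | intermediate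
8 | N-methoxy-N-methylacetamide | CC(=O)N(C)OC | starting material
9 | methyl 4-acetyl-7-methyl-3-oxooct-6-enoate (racemic at C4) | CC(=O)C(CC=C(C)C)C(=O)CC(=O)OC | intermediate
10 | 4-hydroxy-6-methyl-5-(3-methylbut-2-en-1-yl)-2H-pyran-2-one | Cc1oc(=O)cc(O)c1CC=C(C)C | intermediate
11 | (S)-2-methylbutanoic acid | CC[C@H](C)C(=O)O | starting material
12 | N,O-dimethylhydroxylamine hydrochloride | CNOC.Cl | starting material
13 | (S)-1-(1H-imidazol-1-yl)-2-methylbutan-1-one (not isolated) | CC[C@H](C)C(=O)n1ccnc1 | intermediate
14 | (S)-N-methoxy-N,2-dimethylbutanamide | CC[C@H](C)C(=O)N(C)OC | intermediate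
15 | 4-hydroxy-6-[(3S)-3-methyl-2-oxopentyl]-5-(3-methylbut-2-en-1-yl)-2H-pyran-2-one | CC[C@H](C)C(=O)Cc1oc(=O)cc(O)c1CC=C(C)C | intermediate
16 | formaldehyde | C=O | starting material
17 | 6-ethyl-5-methyl-3-methylidene-2H-pyran-2,4(3H)-dione (not isolated) | CCC1=C(C)C(=O)C(=C)C(=O)O1 | intermediate
18 | 6-ethyl-4-hydroxy-3-({4-hydroxy-6-[(3S)-3-methyl-2-oxopentyl]-5-(3-methylbut-2-en-1-yl)-2-oxo-2H-pyran-3-yl}methyl)-5-methyl-2H-pyran-2-one | CC[C@H](C)C(=O)Cc1oc(=O)c(Cc2c(O)c(C)c(CC)oc2=O)c(O)c1CC=C(C)C | intermediate
19 | dimethyl 2-(2-methyl-3-oxopentanoyl)-4-[(6S)-6-methyl-2-(3-methylbut-2-en-1-yl)-3,5-dioxooctanoyl]pentanedioate (magnesium chelate, mixture of diastereomers, not isolated) | COC(=O)C(CC(C(=O)OC)C(=O)C(C)C(=O)CC)C(=O)C(CC=C(C)C)C(=O)CC(=O)[C@@H](C)CC | intermediate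
20 | methyl 4-methyl-3,5-dioxo-2-{[2,4,6-trihydroxy-3-[(2S)-2-methylbutanoyl]-5-(3-methylbut-2-en-1-yl)phenyl]methyl}heptanoate (mixture of diastereomers at C2 and C4, both lost in step 10) | CCC(=O)C(C)C(=O)C(Cc1c(O)c(CC=C(C)C)c(O)c(C(=O)[C@@H](C)CC)c1O)C(=O)OC | intermediate
21 | 6-ethyl-4-hydroxy-5-methyl-3-{[2,4,6-trihydroxy-3-[(2S)-2-methylbutanoyl]-5-(3-methylbut-2-en-1-yl)phenyl]methyl}-2H-pyran-2-one | CCc1oc(=O)c(Cc2c(O)c(CC=C(C)C)c(O)c(C(=O)[C@@H](C)CC)c2O)c(O)c1C | target

Total step count: 10. Longest linear sequence: 7 steps (steps 3, 4, 5, 7, 8, 9, 10).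

Steps most likely to fail

Step 9. The chain of 19 may be held in reversible non-aromatic aldol or Claisen rings or be cut by retro-Claisen attack of methoxide. The two halves may exchange across the methylene bridge by retro-Michael fragmentation. The ring-opened ring B side chain may condense with a neighbouring phenol to a chromene on acidification, which would also spoil step 10. Fallback: the arene is formed before the bridge exists, so that no second lactone meets methoxide. From 15, Mg(OMe)2 in MeOH at 65 °C should give (S)-2-methyl-1-[2,4,6-trihydroxy-3-(3-methylbut-2-en-1-yl)phenyl]butan-1-one F1 by the same ring transformation on its simplest substrate class. F1, pyrone 4 and formaldehyde (EtOH, NaOAc, rt) are then joined by Knoevenagel condensation and Michael addition to 21, where the route is rejoined at its last compound; steps 8 to 10 fall away.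

Step 8. Either pyrone may couple with itself, and the methide may attack the side-chain methylene of 15 instead of C3. Fallback: the electrophile is preformed on the cheap partner. From 4, Me2N=CH2+ I− (dimethylmethyleneiminium iodide) in MeCN gives the Mannich base 3-[(dimethylamino)methyl]-6-ethyl-4-hydroxy-5-methyl-2H-pyran-2-one F2 as an isolable betaine. Heated with 15 (1.0 eq) in MeCN at 70 °C, F2 loses dimethylamine and passes its methide to C3 of 15 only, which returns to 18.

Step 7. Proton transfer may win over acylation (from the α-CH of the amide, or between dianion and adduct), which would mean low conversion or partial racemisation. Fallback: aldol addition and oxidation in place of acylation. From 10, the same dianion is added at −78 °C to freshly distilled (S)-2-methylbutanal F3, which is attacked faster than it is deprotonated, to give 4-hydroxy-6-[(3S)-2-hydroxy-3-methylpentyl]-5-(3-methylbut-2-en-1-yl)-2H-pyran-2-one F4 as a mixture of carbinol epimers. Dess–Martin oxidation of the secondary alcohol (NaHCO3, CH2Cl2, 0 °C) returns to 15.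

Further compounds

F1 | step 9 | (S)-2-methyl-1-[2,4,6-trihydroxy-3-(3-methylbut-2-en-1-yl)phenyl]butan-1-one | CC[C@H](C)C(=O)c1c(O)cc(O)c(CC=C(C)C)c1O
F2 | step 8 | 3-[(dimethylamino)methyl]-6-ethyl-4-hydroxy-5-methyl-2H-pyran-2-one | CCc1oc(=O)c(CN(C)C)c(O)c1C
F3 | step 7 | (S)-2-methylbutanal | CC[C@H](C)C=O
F4 | step 7 | 4-hydroxy-6-[(3S)-2-hydroxy-3-methylpentyl]-5-(3-methylbut-2-en-1-yl)-2H-pyran-2-one | CC[C@H](C)C(O)Cc1oc(=O)cc(O)c1CC=C(C)C
A1 | direct plan | benzene-1,3,5-triol (phloroglucinol) | Oc1cc(O)cc(O)c1
A2 | direct plan | (S)-2-methyl-1-(2,4,6-trihydroxyphenyl)butan-1-one | CC[C@H](C)C(=O)c1c(O)cc(O)cc1O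
A3 | direct plan | (S)-2-methyl-1-[2,4,6-trihydroxy-3-(3-methylbut-2-en-1-yl)phenyl]butan-1-one (identical with F1) | CC[C@H](C)C(=O)c1c(O)cc(O)c(CC=C(C)C)c1O
A4 | direct plan | 6-ethyl-4-hydroxy-5-methyl-2H-pyran-2-one (identical with 4) | CCc1oc(=O)cc(O)c1C
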